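Retrosynthetic overview (numbering: C1 lactone carbonyl, C2=C3, C4=C5, C6H2, C7=C8, C9=C10, ring C11–C16 with OH on C13 and C15, C17=C18, C19 carbinol, C20–C22, C23 carbinol carbon of the lactone, C24 methyl)
1. The 20-membered lactone is closed last at C3–C4 by intramolecular Stille coupling; the C1–O ester comes from a Mitsunobu inversion at C23, C7=C8 from a Z-selective Wittig reaction on a C8 enal, and C17=C18/C19 from Horner–Wadsworth–Emmons olefination followed by CBS reduction.
2. In the cyclohexane, C15–OH comes from a C13-hydroxyl-directed reduction of a C15 ketone; together with a C17 ester on C16 this is a β-keto ester.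
3. Key disconnection C11–C16: the β-keto ester is the [3,3] product of an eight-membered cyclic allyl vinyl ether (ring O–C9–C10=C11–C12–C13–C14–C15, exocyclic C15=C16–CO2Me), which contracts to the six-membered ring C11–C16 with C9-to-C11 chirality transfer and an E C9=C10 bond.
4. The oxocene comes from ring-closing metathesis (C10=C11) of the oxa-Michael adduct of a C8–C10 butenol (from (S)-glycidol) and a C11–C17 ynoate (from (R)-epichlorohydrin and methyl propiolate). Ring order: eight-membered ether, then cyclohexane by contraction, then the 20-membered lactone.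
5. Enabling feature: the ring bond C11–C16 lies between the exocyclic E olefin C9=C10 on C11 and the oxygen-bearing ring carbon C15, so C9=C10–C11–C16–C15(=O) is a γ,δ-unsaturated carbonyl unit whose oxygen can be tied back to C9 through an eight-membered ring; the C13 oxygen, 1,3 to C15, then steers the reduction.

Key step: step 9

Remark: β-keto ester 13 is written as its keto tautomer with C16 trans to C11; this centre is assumed to equilibrate through the enol until step 11 fixes it.
Abbreviations: PMB = 4-methoxybenzyl, TES = triethylsilyl, TBS = tert-butyldimethylsilyl.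

Step 1
Reactants: 1 (2R)-2-(chloromethyl)oxirane [(R)-epichlorohydrin]
Product: 2 (2R)-1-chloropent-4-en-2-ol
Conditions: CH2=CHMgBr, CuI (cat.), THF, −40 °C; then H2O
Reagents that add atoms: vinylmagnesium bromide, C=C[Mg]Br
Why: Copper-catalysed Grignard opening of the epoxide at its unsubstituted carbon should outrun chloride displacement and leaves the stereocentre (the future C13) untouched.

Step 2
Reactants: 2 (2R)-1-chloropent-4-en-2-ol
Product: 3 (2R)-2-(prop-2-en-1-yl)oxirane
Conditions: NaOH (powdered), Et2O, 0 °C to rt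
Reagents that add atoms: none
Why: Intramolecular Williamson ether synthesis closes the oxirane without breaking a bond at the stereocentre, so the R configuration is kept.

Step 3
Reactants: 3 (2R)-2-(prop-2-en-1-yl)oxirane; 4 methyl prop-2-ynoate
Product: 6 methyl (5R)-5-hydroxyoct-7-en-2-ynoate, via lithiated methyl propiolate 5 (not isolated)
Conditions: n-BuLi, THF, −78 °C; BF3·OEt2, then 3, −78 °C; then H2O
Reagents that add atoms: none
Why: BF3-assisted alkynylation of a terminal epoxide by a lithium acetylide occurs at the CH2 terminus and gives the homopropargylic alcohol with the C13 centre unchanged.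

Step 4
Reactants: 6 methyl (5R)-5-hydroxyoct-7-en-2-ynoate
Product: 7 methyl (5R)-5-[(triethylsilyl)oxy]oct-7-en-2-ynoate
Conditions: Et3SiCl, imidazole, CH2Cl2, 0 °C
Reagents that add atoms: chlorotriethylsilane, CC[Si](Cl)(CC)CC
Why: Standard silyl ether formation; the TES group masks the C13 hydroxyl for the conjugate addition and can later be removed in the presence of the PMB ether.

Step 5
Reactants: 8 [(2S)-oxiran-2-yl]methanol [(S)-glycidol]
Product: 9 (2R)-2-{[(4-methoxyphenyl)methoxy]methyl}oxirane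
Conditions: NaH, 4-MeOC6H4CH2Cl, Bu4NI (cat.), THF/DMF, 0 °C to rt
Reagents that add atoms: 4-methoxybenzyl chloride, COc1ccc(CCl)cc1
Why: Williamson etherification of the primary alkoxide; no bond to the stereocentre is broken (the descriptor changes from S to R only because the substituent priorities change).

Step 6
Reactants: 9 (2R)-2-{[(4-methoxyphenyl)methoxy]methyl}oxirane
Product: 10 (2R)-1-[(4-methoxyphenyl)methoxy]but-3-en-2-ol
Conditions: Me3S+ I−, n-BuLi, THF, −10 °C to rt
Reagents that add atoms: trimethylsulfonium iodide, C[S+](C)C.[I-]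
Why: Epoxide-to-allylic-alcohol homologation with dimethylsulfonium methylide (Corey–Chaykovsky-type ylide opening at CH2, then elimination of dimethyl sulfide) installs the vinyl carbon C10 and leaves the carbinol centre, the future chirality source C9, intact.

Step 7
Reactants: 7 methyl (5R)-5-[(triethylsilyl)oxy]oct-7-en-2-ynoate; 10 (2R)-1-[(4-methoxyphenyl)methoxy]but-3-en-2-ol
Product: 11 methyl (2E,5R)-3-{[(2R)-1-[(4-methoxyphenyl)methoxy]but-3-en-2-yl]oxy}-5-[(triethylsilyl)oxy]octa-2,7-dienoate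
Conditions: PMe3 (20 mol%), CH2Cl2, 0 °C to rt
Reagents that add atoms: none
Why: Trialkylphosphine-catalysed oxa-Michael addition of an alcohol to an alkynoate forms the O–C15 bond and should give the E β-alkoxy enoate (thermodynamic isomer); neither stereocentre is involved.

Step 8
Reactants: 11 methyl (2E,5R)-3-{[(2R)-1-[(4-methoxyphenyl)methoxy]but-3-en-2-yl]oxy}-5-[(triethylsilyl)oxy]octa-2,7-dienoate
Product: 12 oxocene, methyl (2E)-2-[(4R,6Z,8R)-8-{[(4-methoxyphenyl)methoxy]methyl}-4-[(triethylsilyl)oxy]-3,4,5,8-tetrahydro-2H-oxocin-2-ylidene]acetate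
Conditions: second-generation Grubbs catalyst (H2IMes)(PCy3)Cl2Ru=CHPh (5 mol%), CH2Cl2 (2 mM), 40 °C
Reagents that add atoms: none
Why: Ring-closing olefin metathesis of the two monosubstituted olefins forms C10=C11, necessarily cis in the eight-membered ring, while the trisubstituted electron-poor enol ether double bond is inert; eight-membered cyclic ethers are accessible by this reaction at high dilution.

Step 9
Reactants: 12 oxocene, methyl (2E)-2-[(4R,6Z,8R)-8-{[(4-methoxyphenyl)methoxy]methyl}-4-[(triethylsilyl)oxy]-3,4,5,8-tetrahydro-2H-oxocin-2-ylidene]acetate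
Product: 13 methyl (1S,4R,6S)-6-{(1E)-3-[(4-methoxyphenyl)methoxy]prop-1-en-1-yl}-2-oxo-4-[(triethylsilyl)oxy]cyclohexane-1-carboxylate
Conditions: toluene (5 mM), base-washed sealed tube, 150 °C
Reagents that add atoms: none
Why: Proposed new method: on heating, the allyl vinyl ether C16=C15–O–C9–C10=C11 held inside the oxocene should undergo a concerted suprafacial [3,3]-sigmatropic (Claisen) shift in which the exocyclic enol carbon C16 bonds to the ring olefin carbon C11 while the C9–O bond breaks, so that O and C9–C10 leave the ring and the eight-membered ether contracts to the six-membered carbocycle with C15 as ketone; the closest known reaction types are the thermal Claisen rearrangement of acyclic β-allyloxyacrylates and the ring-size-changing Claisen rearrangements of 2-alkylidene cyclic ethers and of macrolactone ketene acetals, but this exocyclic-vinyl/endocyclic-allyl topology on an eight-membered ring has not been described. The carbocycle closes in a 6-(enolendo)-exo-trig sense as one ring of a bicyclo[3.3.1]-like transition state whose six-centre array can only be a chair, because the three-atom C12–C14 tether cannot span the boat. C11 is set by 1,3-chirality transfer from C9: only the chair with the C9 CH2OPMB group exo (pseudo-equatorial) is accessible, which fixes the face of C11 (9R gives 11S) and at the same time the E geometry of the new C9=C10 bond. C16 arises trans to the C11 alkenyl group from the E enol ether and, as the α-carbon of a β-keto ester, stays under thermodynamic control in favour of the trans-diequatorial isomer. The step needs [3,3] selectivity over ionisation of the allylic C9–O bond (elimination or 1,3-shift), which the non-polar acid-free medium should secure, and the correct folding face, which the C13 silyloxy group reinforces because it is also exo in the productive transition state (matched with C9).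

Step 10
Reactants: 13 methyl (1S,4R,6S)-6-{(1E)-3-[(4-methoxyphenyl)methoxy]prop-1-en-1-yl}-2-oxo-4-[(triethylsilyl)oxy]cyclohexane-1-carboxylate
Product: 14 methyl (1S,4R,6S)-4-hydroxy-6-{(1E)-3-[(4-methoxyphenyl)methoxy]prop-1-en-1-yl}-2-oxocyclohexane-1-carboxylate
Conditions: HF·pyridine, pyridine, THF, 0 °C
Reagents that add atoms: none
Why: Buffered fluoride-mediated silyl ether cleavage removes the TES group selectively and frees the C13 hydroxyl that must direct the next step.

Step 11
Reactants: 14 methyl (1S,4R,6S)-4-hydroxy-6-{(1E)-3-[(4-methoxyphenyl)methoxy]prop-1-en-1-yl}-2-oxocyclohexane-1-carboxylate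
Product: 15 methyl (1S,2S,4R,6S)-2,4-dihydroxy-6-{(1E)-3-[(4-methoxyphenyl)methoxy]prop-1-en-1-yl}cyclohexane-1-carboxylate
Conditions: Me4NBH(OAc)3, MeCN/AcOH (1:1), −30 °C
Reagents that add atoms: none
Why: Evans–Saksena hydroxyl-directed reduction: the axial C13 alkoxy-diacetoxyborohydride delivers hydride intramolecularly to the syn face of the C15 ketone, so the new C15 alcohol is equatorial and anti to C13–OH, and the keto tautomer that is reduced carries the ester equatorial (C16 trans to both neighbours).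

Step 12
Reactants: 15 methyl (1S,2S,4R,6S)-2,4-dihydroxy-6-{(1E)-3-[(4-methoxyphenyl)methoxy]prop-1-en-1-yl}cyclohexane-1-carboxylate
Product: 16 methyl (1S,2S,4R,6S)-2,4-bis{[tert-butyl(dimethyl)silyl]oxy}-6-{(1E)-3-[(4-methoxyphenyl)methoxy]prop-1-en-1-yl}cyclohexane-1-carboxylate
Conditions: TBSOTf, 2,6-lutidine, CH2Cl2, −78 to 0 °C
Reagents that add atoms: tert-butyldimethylsilyl trifluoromethanesulfonate, CC(C)(C)[Si](C)(C)OS(=O)(=O)C(F)(F)F
Why: Silylation with the silyl triflate protects the axial and the hindered equatorial hydroxyl alike.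

Step 13
Reactants: 16 methyl (1S,2S,4R,6S)-2,4-bis{[tert-butyl(dimethyl)silyl]oxy}-6-{(1E)-3-[(4-methoxyphenyl)methoxy]prop-1-en-1-yl}cyclohexane-1-carboxylate
Product: 17 [(1R,2S,4R,6S)-2,4-bis{[tert-butyl(dimethyl)silyl]oxy}-6-{(1E)-3-[(4-methoxyphenyl)methoxy]prop-1-en-1-yl}cyclohexyl]methanol
Conditions: i-Bu2AlH, CH2Cl2, −78 to 0 °C; Rochelle salt work-up
Reagents that add atoms: none
Why: Aluminium hydride reduction of the ester to the primary alcohol; the two-step access to the aldehyde avoids partial or over-reduction of this hindered ester.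

Step 14
Reactants: 17 [(1R,2S,4R,6S)-2,4-bis{[tert-butyl(dimethyl)silyl]oxy}-6-{(1E)-3-[(4-methoxyphenyl)methoxy]prop-1-en-1-yl}cyclohexyl]methanol
Product: 18 (1S,2S,4R,6S)-2,4-bis{[tert-butyl(dimethyl)silyl]oxy}-6-{(1E)-3-[(4-methoxyphenyl)methoxy]prop-1-en-1-yl}cyclohexane-1-carbaldehyde
Conditions: Dess–Martin periodinane, NaHCO3, CH2Cl2, 0 °C to rt
Reagents that add atoms: none
Why: Dess–Martin oxidation under buffered, non-epimerising conditions gives the C17 aldehyde with the β-silyloxy group intact.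

Step 15
Reactants: 19 (3R)-butane-1,3-diol
Product: 20 (2S,4R)-2-(4-methoxyphenyl)-4-methyl-1,3-dioxane
Conditions: 4-MeOC6H4CH(OMe)2, camphorsulfonic acid (cat.), CH2Cl2, rt
Reagents that add atoms: 4-methoxybenzaldehyde dimethyl acetal, COc1ccc(C(OC)OC)cc1
Why: Acid-catalysed transacetalisation under thermodynamic control gives the cis-2,4-diequatorial 1,3-dioxane.

Step 16
Reactants: 20 (2S,4R)-2-(4-methoxyphenyl)-4-methyl-1,3-dioxane
Product: 21 (3R)-3-[(4-methoxyphenyl)methoxy]butan-1-ol
Conditions: i-Bu2AlH, CH2Cl2, −78 to 0 °C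
Reagents that add atoms: none
Why: Regioselective reductive acetal opening: aluminium binds the less hindered primary-side oxygen and hydride cleaves that C–O bond, leaving the PMB ether on the secondary oxygen.

Step 17
Reactants: 21 (3R)-3-[(4-methoxyphenyl)methoxy]butan-1-ol
Product: 22 1-({[(2R)-4-iodobutan-2-yl]oxy}methyl)-4-methoxybenzene
Conditions: I2, PPh3, imidazole, CH2Cl2, 0 °C to rt
Reagents that add atoms: iodine, II
Why: Appel-type iodination of the primary alcohol by SN2 displacement of the oxyphosphonium; the stereocentre is remote.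

Step 18
Reactants: 22 1-({[(2R)-4-iodobutan-2-yl]oxy}methyl)-4-methoxybenzene; 23 dimethyl (2-oxopropyl)phosphonate
Product: 25 dimethyl {(6R)-6-[(4-methoxyphenyl)methoxy]-2-oxoheptyl}phosphonate, via phosphonate dianion 24 (not isolated)
Conditions: NaH, THF, 0 °C; n-BuLi, 0 °C; then 22, 0 °C to rt; then H2O
Reagents that add atoms: none
Why: γ-Alkylation of a β-ketophosphonate dianion by a primary iodide occurs at the more basic terminal carbanion.

Step 19
Reactants: 18 (1S,2S,4R,6S)-2,4-bis{[tert-butyl(dimethyl)silyl]oxy}-6-{(1E)-3-[(4-methoxyphenyl)methoxy]prop-1-en-1-yl}cyclohexane-1-carbaldehyde; 25 dimethyl {(6R)-6-[(4-methoxyphenyl)methoxy]-2-oxoheptyl}phosphonate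
Product: 26 (1E,7R)-1-[(1S,2S,4R,6S)-2,4-bis{[tert-butyl(dimethyl)silyl]oxy}-6-{(1E)-3-[(4-methoxyphenyl)methoxy]prop-1-en-1-yl}cyclohexyl]-7-[(4-methoxyphenyl)methoxy]oct-1-en-3-one
Conditions: Ba(OH)2, THF/H2O (40:1), rt
Reagents that add atoms: none
Why: Horner–Wadsworth–Emmons olefination with a β-ketophosphonate under mild barium hydroxide activation gives the E enone; the α-centre C16 already has the thermodynamically preferred equatorial configuration.

Step 20
Reactants: 26 (1E,7R)-1-[(1S,2S,4R,6S)-2,4-bis{[tert-butyl(dimethyl)silyl]oxy}-6-{(1E)-3-[(4-methoxyphenyl)methoxy]prop-1-en-1-yl}cyclohexyl]-7-[(4-methoxyphenyl)methoxy]oct-1-en-3-one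
Product: 27 (1E,3S,7R)-1-[(1S,2S,4R,6S)-2,4-bis{[tert-butyl(dimethyl)silyl]oxy}-6-{(1E)-3-[(4-methoxyphenyl)methoxy]prop-1-en-1-yl}cyclohexyl]-7-[(4-methoxyphenyl)methoxy]oct-1-en-3-ol
Conditions: (R)-2-methyl-CBS-oxazaborolidine (30 mol%), catecholborane, toluene, −78 °C; then MeOH, aq. NaOH
Reagents that add atoms: none
Why: Corey–Bakshi–Shibata reduction; with the alkenyl group as the large and the alkyl chain as the small substituent, the (R)-oxazaborolidine should deliver hydride to the face that gives the (19S) allylic alcohol, with 1,2-reduction only.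

Step 21
Reactants: 27 (1E,3S,7R)-1-[(1S,2S,4R,6S)-2,4-bis{[tert-butyl(dimethyl)silyl]oxy}-6-{(1E)-3-[(4-methoxyphenyl)methoxy]prop-1-en-1-yl}cyclohexyl]-7-[(4-methoxyphenyl)methoxy]oct-1-en-3-ol
Product: 28 C19 tert-butyldimethylsilyl ether of 27 (tris-TBS, bis-PMB ether)
Conditions: TBSOTf, 2,6-lutidine, CH2Cl2, −78 °C
Reagents that add atoms: tert-butyldimethylsilyl trifluoromethanesulfonate, CC(C)(C)[Si](C)(C)OS(=O)(=O)C(F)(F)F
Why: Silyl ether formation protects the allylic C19 alcohol before the oxidation at C8.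

Step 22
Reactants: 28 C19 tert-butyldimethylsilyl ether of 27
Product: 29 (2R,6S,7E)-8-[(1S,2S,4R,6S)-2,4-bis{[tert-butyl(dimethyl)silyl]oxy}-6-[(1E)-3-hydroxyprop-1-en-1-yl]cyclohexyl]-6-{[tert-butyl(dimethyl)silyl]oxy}oct-7-en-2-ol
Conditions: DDQ, CH2Cl2/pH 7 buffer (10:1), 0 °C
Reagents that add atoms: none
Why: Oxidative cleavage of both PMB ethers by single-electron oxidation with DDQ, to which silyl ethers and isolated olefins are inert.

Step 23
Reactants: 29 (2R,6S,7E)-8-[(1S,2S,4R,6S)-2,4-bis{[tert-butyl(dimethyl)silyl]oxy}-6-[(1E)-3-hydroxyprop-1-en-1-yl]cyclohexyl]-6-{[tert-butyl(dimethyl)silyl]oxy}oct-7-en-2-ol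
Product: 30 (2E)-3-[(1S,2S,3S,5R)-3,5-bis{[tert-butyl(dimethyl)silyl]oxy}-2-[(1E,3S,7R)-3-{[tert-butyl(dimethyl)silyl]oxy}-7-hydroxyoct-1-en-1-yl]cyclohexyl]prop-2-enal
Conditions: MnO2 (activated), CH2Cl2, rt
Reagents that add atoms: none
Why: Chemoselective allylic oxidation: MnO2 oxidises only the allylic primary alcohol, so the C8 enal forms while the saturated C23 alcohol is untouched.

Step 24
Reactants: 31 but-3-yn-1-ol
Product: 32 (3E)-4-(tributylstannyl)but-3-en-1-ol
Conditions: Bu3SnH, AIBN (cat.), toluene, 85 °C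
Reagents that add atoms: tributyltin hydride, CCCC[SnH](CCCC)CCCC
Why: Radical hydrostannylation of a terminal alkyne; reversible stannyl-radical addition at this temperature should drive the mixture to the E β-stannyl olefin.

Step 25
Reactants: 32 (3E)-4-(tributylstannyl)but-3-en-1-ol
Product: 33 [(1E)-4-bromobut-1-en-1-yl](tributyl)stannane
Conditions: CBr4, PPh3, Et3N (trace), CH2Cl2, 0 °C
Reagents that add atoms: tetrabromomethane, BrC(Br)(Br)Br
Why: Appel bromination under neutral conditions tolerates the acid-labile vinylstannane.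

Step 26
Reactants: 33 [(1E)-4-bromobut-1-en-1-yl](tributyl)stannane
Product: 34 triphenyl[(3E)-4-(tributylstannyl)but-3-en-1-yl]phosphonium bromide
Conditions: PPh3, i-Pr2NEt (cat.), MeCN, 80 °C
Reagents that add atoms: triphenylphosphine, c1ccc(cc1)P(c1ccccc1)c1ccccc1
Why: SN2 quaternisation of triphenylphosphine by the primary bromide gives the Wittig salt.

Step 27
Reactants: 30 (2E)-3-[(1S,2S,3S,5R)-3,5-bis{[tert-butyl(dimethyl)silyl]oxy}-2-[(1E,3S,7R)-3-{[tert-butyl(dimethyl)silyl]oxy}-7-hydroxyoct-1-en-1-yl]cyclohexyl]prop-2-enal; 34 triphenyl[(3E)-4-(tributylstannyl)but-3-en-1-yl]phosphonium bromide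
Product: 36 (2R,6S,7E)-8-[(1S,2S,4R,6S)-2,4-bis{[tert-butyl(dimethyl)silyl]oxy}-6-[(1E,3Z,6E)-7-(tributylstannyl)hepta-1,3,6-trien-1-yl]cyclohexyl]-6-{[tert-butyl(dimethyl)silyl]oxy}oct-7-en-2-ol, via phosphonium ylide 35 (not isolated)
Conditions: NaN(SiMe3)2, THF, −78 to 0 °C; then 30, −78 °C to rt
Reagents that add atoms: none
Why: Wittig olefination of the E enal with a non-stabilised ylide under lithium-free conditions should give the 7Z olefin through the kinetically favoured cis-oxaphosphetane, and excess ylide tolerates the free C23 hydroxyl.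

Step 28
Reactants: 36 (2R,6S,7E)-8-[(1S,2S,4R,6S)-2,4-bis{[tert-butyl(dimethyl)silyl]oxy}-6-[(1E,3Z,6E)-7-(tributylstannyl)hepta-1,3,6-trien-1-yl]cyclohexyl]-6-{[tert-butyl(dimethyl)silyl]oxy}oct-7-en-2-ol; 37 (2Z)-3-iodoprop-2-enoic acid
Product: 38 (2S,6S,7E)-8-[(1S,2S,4R,6S)-2,4-bis{[tert-butyl(dimethyl)silyl]oxy}-6-[(1E,3Z,6E)-7-(tributylstannyl)hepta-1,3,6-trien-1-yl]cyclohexyl]-6-{[tert-butyl(dimethyl)silyl]oxy}oct-7-en-2-yl (2Z)-3-iodoprop-2-enoate
Conditions: PPh3, diisopropyl azodicarboxylate, THF, 0 °C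
Reagents that add atoms: none
Why: Mitsunobu esterification proceeds by SN2 displacement of the activated C23 oxygen by the carboxylate, inverting C23 from R to S, under neutral conditions that should not isomerise the Z iodoacrylate.

Step 29
Reactants: 38 (2S,6S,7E)-8-[(1S,2S,4R,6S)-2,4-bis{[tert-butyl(dimethyl)silyl]oxy}-6-[(1E,3Z,6E)-7-(tributylstannyl)hepta-1,3,6-trien-1-yl]cyclohexyl]-6-{[tert-butyl(dimethyl)silyl]oxy}oct-7-en-2-yl (2Z)-3-iodoprop-2-enoate
Product: 39 13,15,19-tris-O-(tert-butyldimethylsilyl) ether of the target macrolactone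
Conditions: Pd2(dba)3 (10 mol%), AsPh3 (40 mol%), i-Pr2NEt, DMF/THF (1 mM), rt
Reagents that add atoms: none
Why: Intramolecular Stille coupling of the Z vinyl iodide with the E vinylstannane forms C3–C4 with retention of both geometries and closes the 20-membered lactone under neutral conditions that spare the doubly allylic C6 methylene; this macrocyclisation mode has close precedent for Z,E-dienoate macrolides.

Step 30
Reactants: 39 13,15,19-tris-O-(tert-butyldimethylsilyl) ether of the target macrolactone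
Product: 40 target macrolactone, (2Z,4E,7Z,9E,17E)-pentaene 20-membered lactone fused at C11–C16 to the cyclohexane-13,15-diol, (11S,13R,15S,16S,19S,23S)
Conditions: HF·pyridine, pyridine, THF, 0 °C to rt
Reagents that add atoms: none
Why: Fluoride-mediated cleavage of the three silyl ethers under buffered, weakly acidic conditions avoids base-induced isomerisation of the skipped tetraene and of the Z enoate.

Compound list
1 | (2R)-2-(chloromethyl)oxirane [(R)-epichlorohydrin] | ClC[C@H]1CO1 | starting material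
2 | (2R)-1-chloropent-4-en-2-ol | C=CC[C@@H](O)CCl | intermediate
3 | (2R)-2-(prop-2-en-1-yl)oxirane | C=CC[C@@H]1CO1 | intermediate
4 | methyl prop-2-ynoate | C#CC(=O)OC | starting material
5 | lithiated methyl propiolate (lithium 3-methoxy-3-oxoprop-1-yn-1-ide) | [Li+].[C-]#CC(=O)OC | intermediate
6 | methyl (5R)-5-hydroxyoct-7-en-2-ynoate | C=CC[C@@H](O)CC#CC(=O)OC | intermediate
7 | methyl (5R)-5-[(triethylsilyl)oxy]oct-7-en-2-ynoate | C=CC[C@@H](O[Si](CC)(CC)CC)CC#CC(=O)OC | intermediate
8 | [(2S)-oxiran-2-yl]methanol [(S)-glycidol] | OC[C@H]1CO1 | starting material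
9 | (2R)-2-{[(4-methoxyphenyl)methoxy]methyl}oxirane | COc1ccc(COC[C@H]2CO2)cc1 | intermediate
10 | (2R)-1-[(4-methoxyphenyl)methoxy]but-3-en-2-ol | COc1ccc(COC[C@H](O)C=C)cc1 | intermediate
11 | methyl (2E,5R)-3-{[(2R)-1-[(4-methoxyphenyl)methoxy]but-3-en-2-yl]oxy}-5-[(triethylsilyl)oxy]octa-2,7-dienoate | COC(=O)/C=C(\C[C@H](O[Si](CC)(CC)CC)CC=C)O[C@@H](COCc1ccc(OC)cc1)C=C | intermediate
12 | methyl (2E)-2-[(4R,6Z,8R)-8-{[(4-methoxyphenyl)methoxy]methyl}-4-[(triethylsilyl)oxy]-3,4,5,8-tetrahydro-2H-oxocin-2-ylidene]acetate | COC(=O)/C=C1\C[C@H](O[Si](CC)(CC)CC)C/C=C\[C@H](COCc2ccc(OC)cc2)O1 | intermediate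
13 | methyl (1S,4R,6S)-6-{(1E)-3-[(4-methoxyphenyl)methoxy]prop-1-en-1-yl}-2-oxo-4-[(triethylsilyl)oxy]cyclohexane-1-carboxylate | COC(=O)[C@H]1[C@H](/C=C/COCc2ccc(OC)cc2)C[C@@H](O[Si](CC)(CC)CC)CC1=O | intermediate
14 | methyl (1S,4R,6S)-4-hydroxy-6-{(1E)-3-[(4-methoxyphenyl)methoxy]prop-1-en-1-yl}-2-oxocyclohexane-1-carboxylate | COC(=O)[C@H]1[C@H](/C=C/COCc2ccc(OC)cc2)C[C@@H](O)CC1=O | intermediate
15 | methyl (1S,2S,4R,6S)-2,4-dihydroxy-6-{(1E)-3-[(4-methoxyphenyl)methoxy]prop-1-en-1-yl}cyclohexane-1-carboxylate | COC(=O)[C@H]1[C@H](/C=C/COCc2ccc(OC)cc2)C[C@@H](O)C[C@@H]1O | intermediate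
16 | methyl (1S,2S,4R,6S)-2,4-bis{[tert-butyl(dimethyl)silyl]oxy}-6-{(1E)-3-[(4-methoxyphenyl)methoxy]prop-1-en-1-yl}cyclohexane-1-carboxylate | COC(=O)[C@H]1[C@H](/C=C/COCc2ccc(OC)cc2)C[C@@H](O[Si](C)(C)C(C)(C)C)C[C@@H]1O[Si](C)(C)C(C)(C)C | intermediate
17 | [(1R,2S,4R,6S)-2,4-bis{[tert-butyl(dimethyl)silyl]oxy}-6-{(1E)-3-[(4-methoxyphenyl)methoxy]prop-1-en-1-yl}cyclohexyl]methanol | OC[C@H]1[C@H](/C=C/COCc2ccc(OC)cc2)C[C@@H](O[Si](C)(C)C(C)(C)C)C[C@@H]1O[Si](C)(C)C(C)(C)C | intermediate
18 | (1S,2S,4R,6S)-2,4-bis{[tert-butyl(dimethyl)silyl]oxy}-6-{(1E)-3-[(4-methoxyphenyl)methoxy]prop-1-en-1-yl}cyclohexane-1-carbaldehyde | O=C[C@H]1[C@H](/C=C/COCc2ccc(OC)cc2)C[C@@H](O[Si](C)(C)C(C)(C)C)C[C@@H]1O[Si](C)(C)C(C)(C)C | intermediate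
19 | (3R)-butane-1,3-diol | C[C@@H](O)CCO | starting material
20 | (2S,4R)-2-(4-methoxyphenyl)-4-methyl-1,3-dioxane | C[C@@H]1CCO[C@H](c2ccc(OC)cc2)O1 | intermediate
21 | (3R)-3-[(4-methoxyphenyl)methoxy]butan-1-ol | C[C@@H](OCc1ccc(OC)cc1)CCO | intermediate
22 | 1-({[(2R)-4-iodobutan-2-yl]oxy}methyl)-4-methoxybenzene | C[C@@H](OCc1ccc(OC)cc1)CCI | intermediate
23 | dimethyl (2-oxopropyl)phosphonate | COP(=O)(OC)CC(C)=O | starting material
24 | phosphonate dianion (sodium lithium salt of dimethyl (2-oxopropyl)phosphonate, C1 and C3 deprotonated) | COP(=O)(OC)[CH-]C(=O)[CH2-].[Na+].[Li+] | intermediate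
25 | dimethyl {(6R)-6-[(4-methoxyphenyl)methoxy]-2-oxoheptyl}phosphonate | COP(=O)(OC)CC(=O)CCC[C@@H](C)OCc1ccc(OC)cc1 | intermediate
26 | (1E,7R)-1-[(1S,2S,4R,6S)-2,4-bis{[tert-butyl(dimethyl)silyl]oxy}-6-{(1E)-3-[(4-methoxyphenyl)methoxy]prop-1-en-1-yl}cyclohexyl]-7-[(4-methoxyphenyl)methoxy]oct-1-en-3-one | C[C@@H](OCc1ccc(OC)cc1)CCCC(=O)/C=C/[C@H]1[C@H](/C=C/COCc2ccc(OC)cc2)C[C@@H](O[Si](C)(C)C(C)(C)C)C[C@@H]1O[Si](C)(C)C(C)(C)C | intermediate
27 | (1E,3S,7R)-1-[(1S,2S,4R,6S)-2,4-bis{[tert-butyl(dimethyl)silyl]oxy}-6-{(1E)-3-[(4-methoxyphenyl)methoxy]prop-1-en-1-yl}cyclohexyl]-7-[(4-methoxyphenyl)methoxy]oct-1-en-3-ol | C[C@@H](OCc1ccc(OC)cc1)CCC[C@H](O)/C=C/[C@H]1[C@H](/C=C/COCc2ccc(OC)cc2)C[C@@H](O[Si](C)(C)C(C)(C)C)C[C@@H]1O[Si](C)(C)C(C)(C)C | intermediate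
28 | C19 tert-butyldimethylsilyl ether of 27 (tris-TBS, bis-PMB ether) | C[C@@H](OCc1ccc(OC)cc1)CCC[C@H](O[Si](C)(C)C(C)(C)C)/C=C/[C@H]1[C@H](/C=C/COCc2ccc(OC)cc2)C[C@@H](O[Si](C)(C)C(C)(C)C)C[C@@H]1O[Si](C)(C)C(C)(C)C | intermediate
29 | (2R,6S,7E)-8-[(1S,2S,4R,6S)-2,4-bis{[tert-butyl(dimethyl)silyl]oxy}-6-[(1E)-3-hydroxyprop-1-en-1-yl]cyclohexyl]-6-{[tert-butyl(dimethyl)silyl]oxy}oct-7-en-2-ol | C[C@@H](O)CCC[C@H](O[Si](C)(C)C(C)(C)C)/C=C/[C@H]1[C@H](/C=C/CO)C[C@@H](O[Si](C)(C)C(C)(C)C)C[C@@H]1O[Si](C)(C)C(C)(C)C | intermediate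
30 | (2E)-3-[(1S,2S,3S,5R)-3,5-bis{[tert-butyl(dimethyl)silyl]oxy}-2-[(1E,3S,7R)-3-{[tert-butyl(dimethyl)silyl]oxy}-7-hydroxyoct-1-en-1-yl]cyclohexyl]prop-2-enal | C[C@@H](O)CCC[C@H](O[Si](C)(C)C(C)(C)C)/C=C/[C@H]1[C@H](/C=C/C=O)C[C@@H](O[Si](C)(C)C(C)(C)C)C[C@@H]1O[Si](C)(C)C(C)(C)C | intermediate
31 | but-3-yn-1-ol | C#CCCO | starting material
32 | (3E)-4-(tributylstannyl)but-3-en-1-ol | CCCC[Sn](CCCC)(CCCC)/C=C/CCO | intermediate
33 | [(1E)-4-bromobut-1-en-1-yl](tributyl)stannane | CCCC[Sn](CCCC)(CCCC)/C=C/CCBr | intermediate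
34 | triphenyl[(3E)-4-(tributylstannyl)but-3-en-1-yl]phosphonium bromide | CCCC[Sn](CCCC)(CCCC)/C=C/CC[P+](c1ccccc1)(c1ccccc1)c1ccccc1.[Br-] | intermediate
35 | phosphonium ylide, triphenyl[(3E)-4-(tributylstannyl)but-3-en-1-ylidene]phosphorane | CCCC[Sn](CCCC)(CCCC)/C=C/CC=P(c1ccccc1)(c1ccccc1)c1ccccc1 | intermediate
36 | (2R,6S,7E)-8-[(1S,2S,4R,6S)-2,4-bis{[tert-butyl(dimethyl)silyl]oxy}-6-[(1E,3Z,6E)-7-(tributylstannyl)hepta-1,3,6-trien-1-yl]cyclohexyl]-6-{[tert-butyl(dimethyl)silyl]oxy}oct-7-en-2-ol | C[C@@H](O)CCC[C@H](O[Si](C)(C)C(C)(C)C)/C=C/[C@H]1[C@H](/C=C/C=C\C/C=C/[Sn](CCCC)(CCCC)CCCC)C[C@@H](O[Si](C)(C)C(C)(C)C)C[C@@H]1O[Si](C)(C)C(C)(C)C | intermediate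
37 | (2Z)-3-iodoprop-2-enoic acid | OC(=O)/C=C\I | starting material
38 | (2S,6S,7E)-8-[(1S,2S,4R,6S)-2,4-bis{[tert-butyl(dimethyl)silyl]oxy}-6-[(1E,3Z,6E)-7-(tributylstannyl)hepta-1,3,6-trien-1-yl]cyclohexyl]-6-{[tert-butyl(dimethyl)silyl]oxy}oct-7-en-2-yl (2Z)-3-iodoprop-2-enoate | C[C@H](OC(=O)/C=C\I)CCC[C@H](O[Si](C)(C)C(C)(C)C)/C=C/[C@H]1[C@H](/C=C/C=C\C/C=C/[Sn](CCCC)(CCCC)CCCC)C[C@@H](O[Si](C)(C)C(C)(C)C)C[C@@H]1O[Si](C)(C)C(C)(C)C | intermediate
39 | 13,15,19-tris-O-(tert-butyldimethylsilyl) ether of the target macrolactone | C[C@H]1CCC[C@H](O[Si](C)(C)C(C)(C)C)/C=C/[C@H]2[C@H](/C=C/C=C\C/C=C/C=C\C(=O)O1)C[C@@H](O[Si](C)(C)C(C)(C)C)C[C@@H]2O[Si](C)(C)C(C)(C)C | intermediate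
40 | target macrolactone CNP0158690.2, (2Z,4E,7Z,9E,11S,13R,15S,16S,17E,19S,23S) | C[C@H]1CCC[C@H](O)/C=C/[C@H]2[C@H](/C=C/C=C\C/C=C/C=C\C(=O)O1)C[C@@H](O)C[C@@H]2O | target

Total step count: 30. Longest linear sequence: 21 steps (steps 1–4, 7–14, 19–23, 27–30).

Steps most likely to fail

Step 9 (Proposed new method). The concerted shift may be outpaced by heterolysis of the allylic C9–O bond, leading to elimination to a triene or to non-stereospecific recombination, or it may need temperatures at which the β-silyloxy ketone product eliminates. The fallback keeps the same ring contraction but changes the bond-forming manifold to a known one. Setting out from 12, catalysis by zerovalent palladium (Pd(PPh3)4, THF, 50 °C) should effect the 1,3 O-to-C allyl transfer that is established for 2-alkylidene-5-vinyl cyclic ethers and for allyl enol ethers of β-keto esters (Tsuji–Trost-type ionisation and recombination). Ionisation of C9–O with inversion gives a π-allylpalladium cation tethered to the β-keto ester enolate, which attacks C11 with a second inversion; six-membered closure is favoured over eight-membered closure at C9, and the syn arrangement of the CH2OPMB group gives the E olefin. The sequence comes back to the route at 13 and makes no new compound.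

Step 8. Ring closure may lose to intermolecular metathesis (oligomerisation), because the E enol ether mainly populates the rotamer in which the C9 and C14 chains point away from each other across the O–C15 bond. The fallback changes the substrate rather than the catalyst or dilution. Setting out from 11, sensitised E-to-Z photoisomerisation of the β-alkoxy enoate (benzophenone, 350 nm, benzene) should give methyl (2Z,5R)-3-{[(2R)-1-[(4-methoxyphenyl)methoxy]but-3-en-2-yl]oxy}-5-[(triethylsilyl)oxy]octa-2,7-dienoate F3, separated from recovered 11. In F3, allylic strain between the ester and the C9 substituent forces the O–C9 bond syn to C14, the rotamer needed for cyclisation. Metathesis under the conditions of step 8 should then give methyl (2Z)-2-[(4R,6Z,8R)-8-{[(4-methoxyphenyl)methoxy]methyl}-4-[(triethylsilyl)oxy]-3,4,5,8-tetrahydro-2H-oxocin-2-ylidene]acetate F4. Heating F4 as in step 9 comes back to the route at 13, because the C16 epimer formed first from the Z enol ether equilibrates through the enol to the trans β-keto ester.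

Step 7. The phosphine may isomerise the ynoate through its γ-hydrogens (allenoate or dienoate formation, γ-addition) faster than the hindered secondary alcohol adds to the β-carbon. The fallback forms the O–C15 bond by addition–elimination instead. Setting out from 6, hydroiodination (NaI, AcOH, 70 °C; trans addition) should give methyl (2Z,5R)-5-hydroxy-3-iodoocta-2,7-dienoate F1. Silylation (Et3SiCl, imidazole) gives methyl (2Z,5R)-3-iodo-5-[(triethylsilyl)oxy]octa-2,7-dienoate F2. The sodium alkoxide of 10 (NaH, THF, 0 °C to rt) then displaces iodide by conjugate addition–elimination and, under these reversible conditions, should settle at the E enol ether; the sequence comes back to the route at 11.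

Further compounds
F0 | step 9 | none | none
F1 | step 7 | methyl (2Z,5R)-5-hydroxy-3-iodoocta-2,7-dienoate | C=CC[C@@H](O)C/C(I)=C/C(=O)OC
F2 | step 7 | methyl (2Z,5R)-3-iodo-5-[(triethylsilyl)oxy]octa-2,7-dienoate | C=CC[C@@H](O[Si](CC)(CC)CC)C/C(I)=C/C(=O)OC
F3 | step 8 | methyl (2Z,5R)-3-{[(2R)-1-[(4-methoxyphenyl)methoxy]but-3-en-2-yl]oxy}-5-[(triethylsilyl)oxy]octa-2,7-dienoate | COC(=O)/C=C(/C[C@H](O[Si](CC)(CC)CC)CC=C)O[C@@H](COCc1ccc(OC)cc1)C=C
F4 | step 8 | methyl (2Z)-2-[(4R,6Z,8R)-8-{[(4-methoxyphenyl)methoxy]methyl}-4-[(triethylsilyl)oxy]-3,4,5,8-tetrahydro-2H-oxocin-2-ylidene]acetate | COC(=O)/C=C1/C[C@H](O[Si](CC)(CC)CC)C/C=C\[C@H](COCc2ccc(OC)cc2)O1
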